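## Retrosynthetic overview

1. Target ⇐ peracid epoxidation of the strained 1(10)-E alkene (ring oxirane formed last) ⇐ 3β-alcohol from ketoreductase reduction of the macrocyclic (4Z)-enone.
2. Ten-membered carbocycle (second ring) ⇐ intramolecular Nozaki–Hiyama–Kishi coupling, C3–C4, of a (Z)-alkenyl iodide with an aldehyde.
3. C7–C8 bond and the α-methylene lactone stereotriad ⇐ zinc Barbier allylation of a (bromomethyl)butenolide with a β,γ-unsaturated aldehyde; C8 is then inverted and acylated in one Mitsunobu step with the epoxy acid.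
4. Butenolide (first ring) ⇐ ring-closing metathesis of the 2-(bromomethyl)acrylate of a (Z)-iodo dienol; its carbinol (C6) comes from Sharpless epoxidation of an enynol and reductive oxirane opening.
5. Epoxy acid ⇐ Sharpless epoxidation of tiglyl alcohol, then RuO4 oxidation; aldehyde ⇐ Negishi carboalumination of a butynyl silyl ether, then oxirane opening.

Assumption: a Prelog-selective ketoreductase that accepts enone 31 is found by screening a commercial enzyme panel; all starting materials are catalogue compounds.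

Locants C1–C15 are germacrane locants: ring carbons C1–C10, lactone α-carbon C11, lactone carbonyl C12, exocyclic methylene C13, methyl C14 on C10, methyl C15 on C4.

## Route

Step 1
Reactants: 1 (E)-2-methylbut-2-en-1-ol (tiglyl alcohol)
Product: 2 [(2S,3S)-2,3-dimethyloxiran-2-yl]methanol
Conditions: Ti(OiPr)4 (10 mol%), L-(+)-diethyl tartrate (12 mol%), t-BuOOH, 4 Å MS, CH2Cl2, −20 °C
Reagents that add atoms: tert-butyl hydroperoxide, CC(C)(C)OO
Why: Katsuki–Sharpless asymmetric epoxidation, in which the titanium–L-(+)-tartrate catalyst delivers oxygen to one enantioface of the achiral E-allylic alcohol and sets both oxirane centres (2S,3S), the first stereocentres of the route, by asymmetric catalysis.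

Step 2
Reactants: 2 [(2S,3S)-2,3-dimethyloxiran-2-yl]methanol
Product: 3 (2R,3S)-2,3-dimethyloxirane-2-carboxylic acid
Conditions: RuCl3 hydrate (2 mol%), NaIO4, CCl4/MeCN/H2O, rt
Reagents that add atoms: water, O
Why: Sharpless RuO4-catalysed oxidation takes the primary alcohol through the aldehyde hydrate to the acid without opening the oxirane, and no stereocentre is touched (the C2 descriptor changes only through CIP priorities).

Step 3
Reactants: 4 tert-butyl(but-3-yn-1-yloxy)dimethylsilane, 5 oxirane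
Product: 7 (3E)-6-{[tert-butyl(dimethyl)silyl]oxy}-4-methylhex-3-en-1-ol, via alkenylalane 6 (not isolated)
Conditions: Me3Al, Cp2ZrCl2 (20 mol%), CH2Cl2, 0 °C to rt; then n-BuLi, THF, −78 °C; then 5, −78 to 0 °C
Reagents that add atoms: trimethylaluminium, C[Al](C)C
Why: Negishi zirconium-catalysed syn-carboalumination fixes the E-trisubstituted alkene (C10=C1 with C14), and the derived alanate opens oxirane with retention of alkene geometry.

Step 4
Reactants: 7 (3E)-6-{[tert-butyl(dimethyl)silyl]oxy}-4-methylhex-3-en-1-ol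
Product: 8 tert-butyl{[(3E)-6-{[tert-butyl(diphenyl)silyl]oxy}-3-methylhex-3-en-1-yl]oxy}dimethylsilane
Conditions: TBDPSCl, imidazole, DMF, rt
Reagents that add atoms: tert-butyl(chloro)diphenylsilane, CC(C)(C)[Si](Cl)(c1ccccc1)c1ccccc1
Why: Routine silylation protects the future C3 oxygen with a group that survives the later acidic removal of the TBS ether.

Step 5
Reactants: 8 tert-butyl{[(3E)-6-{[tert-butyl(diphenyl)silyl]oxy}-3-methylhex-3-en-1-yl]oxy}dimethylsilane
Product: 9 (3E)-6-{[tert-butyl(diphenyl)silyl]oxy}-3-methylhex-3-en-1-ol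
Conditions: PPTS (cat.), MeOH, rt
Reagents that add atoms: none
Why: Acid-catalysed methanolysis cleaves the primary TBS ether much faster than the TBDPS ether, which frees only the future C8 oxygen.

Step 6
Reactants: 9 (3E)-6-{[tert-butyl(diphenyl)silyl]oxy}-3-methylhex-3-en-1-ol
Product: 10 (3E)-6-{[tert-butyl(diphenyl)silyl]oxy}-3-methylhex-3-enal
Conditions: Dess–Martin periodinane, NaHCO3, CH2Cl2, 0 °C (used at once)
Reagents that add atoms: none
Why: Buffered Dess–Martin oxidation is non-basic, so the β,γ-unsaturated aldehyde does not slip into conjugation.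

Step 7
Reactants: 11 but-2-yn-1-ol, 12 ethyl (triphenylphosphoranylidene)acetate
Product: 14 ethyl (2E)-hex-2-en-4-ynoate, via but-2-ynal 13 (not isolated)
Conditions: activated MnO2 (10 equiv), CH2Cl2, rt
Reagents that add atoms: none
Why: Tandem MnO2 oxidation–Wittig olefination traps the volatile ynal in situ, and the stabilised ylide gives the E-enoate.

Step 8
Reactants: 14 ethyl (2E)-hex-2-en-4-ynoate
Product: 15 (2E)-hex-2-en-4-yn-1-ol
Conditions: i-Bu2AlH (2.2 equiv), CH2Cl2, −78 °C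
Reagents that add atoms: none
Why: 1,2-Reduction of the conjugated ester by the aluminium hydride gives the E-allylic alcohol without touching alkene or alkyne.

Step 9
Reactants: 15 (2E)-hex-2-en-4-yn-1-ol
Product: 16 [(2R,3R)-3-(prop-1-yn-1-yl)oxiran-2-yl]methanol
Conditions: Ti(OiPr)4 (10 mol%), D-(−)-diethyl tartrate (12 mol%), t-BuOOH, 4 Å MS, CH2Cl2, −20 °C
Reagents that add atoms: tert-butyl hydroperoxide, CC(C)(C)OO
Why: Katsuki–Sharpless asymmetric epoxidation with the D-(−)-tartrate catalyst sets the (2R,3R) oxirane, whose C3–O bond becomes the C6–O bond of the target, again by asymmetric catalysis on an achiral substrate.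

Step 10
Reactants: 16 [(2R,3R)-3-(prop-1-yn-1-yl)oxiran-2-yl]methanol
Product: 17 (2S,3R)-2-(iodomethyl)-3-(prop-1-yn-1-yl)oxirane
Conditions: I2, PPh3, imidazole, CH2Cl2, 0 °C
Reagents that add atoms: iodine, II
Why: Appel-type (Garegg–Samuelsson) iodination replaces the primary hydroxyl only, and the oxirane centres are untouched (the C2 descriptor changes through CIP priorities alone).

Step 11
Reactants: 17 (2S,3R)-2-(iodomethyl)-3-(prop-1-yn-1-yl)oxirane
Product: 18 (3S)-hex-1-en-4-yn-3-ol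
Conditions: Zn dust, EtOH, 70 °C; aq NH4Cl
Reagents that add atoms: none
Why: Zinc insertion into the C–I bond and β-elimination open the oxirane reductively to the vinyl carbinol, and because the C3–O bond is never broken the carbinol keeps the Sharpless-derived configuration (3S).

Step 12
Reactants: 18 (3S)-hex-1-en-4-yn-3-ol
Product: 20 (3S,4Z)-5-iodohexa-1,4-dien-3-ol, via cyclic alkenylaluminate 19 (not isolated)
Conditions: NaAlH2(OCH2CH2OMe)2 (Red-Al), THF, 0 °C to rt; then I2, THF, −78 °C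
Reagents that add atoms: iodine, II
Why: Hydroxyl-directed trans-hydroalumination places aluminium on the distal alkyne carbon in a five-membered aluminate, and iodinolysis with retention gives the (Z)-alkenyl iodide that carries the C4=C5 geometry of the target.

Step 13
Reactants: 20 (3S,4Z)-5-iodohexa-1,4-dien-3-ol, 21 2-(bromomethyl)prop-2-enoic acid
Product: 22 (3S,4Z)-5-iodohexa-1,4-dien-3-yl 2-(bromomethyl)prop-2-enoate
Conditions: DIC, DMAP (5 mol%), CH2Cl2, 0 °C
Reagents that add atoms: none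
Why: Steglich esterification acylates the secondary alcohol under near-neutral conditions with retention at C6.

Step 14
Reactants: 22 (3S,4Z)-5-iodohexa-1,4-dien-3-yl 2-(bromomethyl)prop-2-enoate
Product: 23 (5S)-3-(bromomethyl)-5-[(1Z)-2-iodoprop-1-en-1-yl]furan-2(5H)-one
Conditions: second-generation Grubbs catalyst (H2IMes)(PCy3)Cl2Ru=CHPh (5 mol%), toluene, 80 °C, 0.01 M
Reagents that add atoms: none
Why: Ring-closing metathesis between the vinyl group and the acrylate alkene forms the butenolide (first ring) with loss of ethene, while the trisubstituted iodoalkene and the stereocentre are inert.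

Step 15
Reactants: 23 (5S)-3-(bromomethyl)-5-[(1Z)-2-iodoprop-1-en-1-yl]furan-2(5H)-one, 10 (3E)-6-{[tert-butyl(diphenyl)silyl]oxy}-3-methylhex-3-enal
Product: 25 (4R,5S)-4-[(1S,3E)-6-{[tert-butyl(diphenyl)silyl]oxy}-1-hydroxy-3-methylhex-3-en-1-yl]-5-[(1Z)-2-iodoprop-1-en-1-yl]-3-methylideneoxolan-2-one, via allylzinc bromide 24 (not isolated)
Conditions: Zn dust, THF/sat. aq NH4Cl, 0 °C to rt
Reagents that add atoms: none
Why: Barbier allylation through the γ-carbon of the ring-locked allylzinc attacks anti to the C5 alkenyl group (6,7-trans lactone, C7 = R) and passes through a closed chair transition state with the aldehyde chain equatorial, which gives the 8α-alcohol (1S).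

Step 16
Reactants: 25 (4R,5S)-4-[(1S,3E)-6-{[tert-butyl(diphenyl)silyl]oxy}-1-hydroxy-3-methylhex-3-en-1-yl]-5-[(1Z)-2-iodoprop-1-en-1-yl]-3-methylideneoxolan-2-one, 3 (2R,3S)-2,3-dimethyloxirane-2-carboxylic acid
Product: 26 (1R,3E)-6-{[tert-butyl(diphenyl)silyl]oxy}-1-{(2S,3R)-2-[(1Z)-2-iodoprop-1-en-1-yl]-4-methylidene-5-oxooxolan-3-yl}-3-methylhex-3-en-1-yl (2R,3S)-2,3-dimethyloxirane-2-carboxylate
Conditions: PPh3, DIAD, THF, 0 °C to rt
Reagents that add atoms: none
Why: Mitsunobu esterification displaces the activated C8 oxygen by the carboxylate with clean SN2 inversion, so the side chain is installed and C8 is corrected to the required 8β (R) configuration in one step.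

Step 17
Reactants: 26 (1R,3E)-6-{[tert-butyl(diphenyl)silyl]oxy}-1-{(2S,3R)-2-[(1Z)-2-iodoprop-1-en-1-yl]-4-methylidene-5-oxooxolan-3-yl}-3-methylhex-3-en-1-yl (2R,3S)-2,3-dimethyloxirane-2-carboxylate
Product: 27 (1R,3E)-6-hydroxy-1-{(2S,3R)-2-[(1Z)-2-iodoprop-1-en-1-yl]-4-methylidene-5-oxooxolan-3-yl}-3-methylhex-3-en-1-yl (2R,3S)-2,3-dimethyloxirane-2-carboxylate
Conditions: HF·pyridine, pyridine, THF, 0 °C to rt
Reagents that add atoms: none
Why: Buffered fluoride desilylation frees the primary alcohol without base, so the α-methylene lactone, the esters and the oxirane survive.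

Step 18
Reactants: 27 (1R,3E)-6-hydroxy-1-{(2S,3R)-2-[(1Z)-2-iodoprop-1-en-1-yl]-4-methylidene-5-oxooxolan-3-yl}-3-methylhex-3-en-1-yl (2R,3S)-2,3-dimethyloxirane-2-carboxylate
Product: 28 (1R,3E)-1-{(2S,3R)-2-[(1Z)-2-iodoprop-1-en-1-yl]-4-methylidene-5-oxooxolan-3-yl}-3-methyl-6-oxohex-3-en-1-yl (2R,3S)-2,3-dimethyloxirane-2-carboxylate
Conditions: Dess–Martin periodinane, NaHCO3, CH2Cl2, 0 °C (used at once)
Reagents that add atoms: none
Why: Buffered Dess–Martin oxidation gives the C3 aldehyde under non-basic conditions that leave the β,γ-alkene in place.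

Step 19
Reactants: 28 (1R,3E)-1-{(2S,3R)-2-[(1Z)-2-iodoprop-1-en-1-yl]-4-methylidene-5-oxooxolan-3-yl}-3-methyl-6-oxohex-3-en-1-yl (2R,3S)-2,3-dimethyloxirane-2-carboxylate
Product: 30 (1(10)E,4Z)-3-hydroxy-8β-{[(2R,3S)-2,3-dimethyloxiran-2-yl]carbonyloxy}germacra-1(10),4,11(13)-trien-6α,12-olide (6R,7R,8R; both C3 epimers), via alkenylchromium dichloride 29 (not isolated)
Conditions: CrCl2 (10 equiv), NiCl2 (2 mol%), degassed DMSO/THF, rt, slow addition, 2 mM
Reagents that add atoms: none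
Why: Intramolecular Nozaki–Hiyama–Kishi coupling adds the alkenylchromium, formed with retention of the Z geometry, chemoselectively to the aldehyde and closes the ten-membered ring at C3–C4; C3 is formed as an epimer mixture that converges in step 20.

Step 20
Reactants: 30 (1(10)E,4Z)-3-hydroxy-8β-{[(2R,3S)-2,3-dimethyloxiran-2-yl]carbonyloxy}germacra-1(10),4,11(13)-trien-6α,12-olide (both C3 epimers)
Product: 31 (1(10)E,4Z)-3-oxo-8β-{[(2R,3S)-2,3-dimethyloxiran-2-yl]carbonyloxy}germacra-1(10),4,11(13)-trien-6α,12-olide (6R,7R,8R)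
Conditions: Dess–Martin periodinane, NaHCO3, CH2Cl2, 0 °C
Reagents that add atoms: none
Why: Dess–Martin oxidation of the allylic alcohol turns both C3 epimers into one (4Z)-enone, whose cis geometry is the stable one in a ten-membered ring.

Step 21
Reactants: 31 (1(10)E,4Z)-3-oxo-8β-{[(2R,3S)-2,3-dimethyloxiran-2-yl]carbonyloxy}germacra-1(10),4,11(13)-trien-6α,12-olide
Product: 32 (1(10)E,4Z)-3β-hydroxy-8β-{[(2R,3S)-2,3-dimethyloxiran-2-yl]carbonyloxy}germacra-1(10),4,11(13)-trien-6α,12-olide (3S,6R,7R,8R)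
Conditions: ketoreductase (KRED, Prelog-selective), NADP+ (cat.), i-PrOH, phosphate buffer pH 7.0, DMSO (10% v/v), 30 °C
Reagents that add atoms: none
Why: A ketoreductase (NADPH-dependent alcohol dehydrogenase, oxidoreductase class EC 1.1.1) delivers hydride to one face of the enone carbonyl in its active site and sets C3 as the (S) 3β-alcohol under neutral conditions, with the alkenes, lactone and esters untouched.

Step 22
Reactants: 32 (1(10)E,4Z)-3β-hydroxy-8β-{[(2R,3S)-2,3-dimethyloxiran-2-yl]carbonyloxy}germacra-1(10),4,11(13)-trien-6α,12-olide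
Product: 33 (4Z)-1β,10α-epoxy-3β-hydroxy-8β-{[(2R,3S)-2,3-dimethyloxiran-2-yl]carbonyloxy}germacra-4,11(13)-dien-6α,12-olide (1R,3S,6R,7R,8R,10R), CNP0268255.6
Conditions: mCPBA (1.1 equiv), NaHCO3, CH2Cl2, 0 °C
Reagents that add atoms: 3-chloroperoxybenzoic acid, OOC(=O)c1cccc(Cl)c1
Why: Prilezhaev epoxidation picks the strained, electron-rich 1(10)-E alkene over the C4=C5 alkene (deactivated by two allylic oxygens) and the conjugated methylene, and attack on the exposed outer face of the ring with C14 on the β side gives the trans 1β,10α-oxirane (1R,10R).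

## Compound list

1 | (E)-2-methylbut-2-en-1-ol | C/C=C(\C)CO | starting material
2 | [(2S,3S)-2,3-dimethyloxiran-2-yl]methanol | OC[C@]1(C)O[C@H]1C | intermediate
3 | (2R,3S)-2,3-dimethyloxirane-2-carboxylic acid | OC(=O)[C@]1(C)O[C@H]1C | intermediate
4 | tert-butyl(but-3-yn-1-yloxy)dimethylsilane | C#CCCO[Si](C)(C)C(C)(C)C | starting material
5 | oxirane | C1CO1 | starting material
6 | (E)-{4-[(tert-butyldimethylsilyl)oxy]-2-methylbut-1-en-1-yl}dimethylalumane | C[Al](C)/C=C(\C)CCO[Si](C)(C)C(C)(C)C | intermediate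
7 | (3E)-6-{[tert-butyl(dimethyl)silyl]oxy}-4-methylhex-3-en-1-ol | OCC/C=C(\C)CCO[Si](C)(C)C(C)(C)C | intermediate
8 | tert-butyl{[(3E)-6-{[tert-butyl(diphenyl)silyl]oxy}-3-methylhex-3-en-1-yl]oxy}dimethylsilane | CC(C)(C)[Si](C)(C)OCC/C(C)=C/CCO[Si](c1ccccc1)(c1ccccc1)C(C)(C)C | intermediate
9 | (3E)-6-{[tert-butyl(diphenyl)silyl]oxy}-3-methylhex-3-en-1-ol | OCC/C(C)=C/CCO[Si](c1ccccc1)(c1ccccc1)C(C)(C)C | intermediate
10 | (3E)-6-{[tert-butyl(diphenyl)silyl]oxy}-3-methylhex-3-enal | O=CC/C(C)=C/CCO[Si](c1ccccc1)(c1ccccc1)C(C)(C)C | intermediate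
11 | but-2-yn-1-ol | CC#CCO | starting material
12 | ethyl (triphenylphosphoranylidene)acetate | CCOC(=O)C=P(c1ccccc1)(c1ccccc1)c1ccccc1 | starting material
13 | but-2-ynal | CC#CC=O | intermediate
14 | ethyl (2E)-hex-2-en-4-ynoate | CCOC(=O)/C=C/C#CC | intermediate
15 | (2E)-hex-2-en-4-yn-1-ol | CC#C/C=C/CO | intermediate
16 | [(2R,3R)-3-(prop-1-yn-1-yl)oxiran-2-yl]methanol | OC[C@H]1O[C@@H]1C#CC | intermediate
17 | (2S,3R)-2-(iodomethyl)-3-(prop-1-yn-1-yl)oxirane | IC[C@H]1O[C@@H]1C#CC | intermediate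
18 | (3S)-hex-1-en-4-yn-3-ol | C=C[C@H](O)C#CC | intermediate
19 | sodium (5S)-5-ethenyl-2,2-bis(2-methoxyethoxy)-3-methyl-2,5-dihydro-1,2-oxaaluminol-2-uide | [Na+].C=C[C@@H]1O[Al-](OCCOC)(OCCOC)C(C)=C1 | intermediate
20 | (3S,4Z)-5-iodohexa-1,4-dien-3-ol | C=C[C@H](O)/C=C(/C)I | intermediate
21 | 2-(bromomethyl)prop-2-enoic acid | OC(=O)C(=C)CBr | starting material
22 | (3S,4Z)-5-iodohexa-1,4-dien-3-yl 2-(bromomethyl)prop-2-enoate | C=C[C@H](OC(=O)C(=C)CBr)/C=C(/C)I | intermediate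
23 | (5S)-3-(bromomethyl)-5-[(1Z)-2-iodoprop-1-en-1-yl]furan-2(5H)-one | BrCC1=C[C@@H](/C=C(/C)I)OC1=O | intermediate
24 | bromo{[(5S)-5-[(1Z)-2-iodoprop-1-en-1-yl]-2-oxo-2,5-dihydrofuran-3-yl]methyl}zinc | Br[Zn]CC1=C[C@@H](/C=C(/C)I)OC1=O | intermediate
25 | (4R,5S)-4-[(1S,3E)-6-{[tert-butyl(diphenyl)silyl]oxy}-1-hydroxy-3-methylhex-3-en-1-yl]-5-[(1Z)-2-iodoprop-1-en-1-yl]-3-methylideneoxolan-2-one | C=C1C(=O)O[C@H](/C=C(/C)I)[C@H]1[C@@H](O)C/C(C)=C/CCO[Si](c1ccccc1)(c1ccccc1)C(C)(C)C | intermediate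
26 | (1R,3E)-6-{[tert-butyl(diphenyl)silyl]oxy}-1-{(2S,3R)-2-[(1Z)-2-iodoprop-1-en-1-yl]-4-methylidene-5-oxooxolan-3-yl}-3-methylhex-3-en-1-yl (2R,3S)-2,3-dimethyloxirane-2-carboxylate | C=C1C(=O)O[C@H](/C=C(/C)I)[C@H]1[C@H](OC(=O)[C@]2(C)O[C@H]2C)C/C(C)=C/CCO[Si](c1ccccc1)(c1ccccc1)C(C)(C)C | intermediate
27 | (1R,3E)-6-hydroxy-1-{(2S,3R)-2-[(1Z)-2-iodoprop-1-en-1-yl]-4-methylidene-5-oxooxolan-3-yl}-3-methylhex-3-en-1-yl (2R,3S)-2,3-dimethyloxirane-2-carboxylate | C=C1C(=O)O[C@H](/C=C(/C)I)[C@H]1[C@H](OC(=O)[C@]2(C)O[C@H]2C)C/C(C)=C/CCO | intermediate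
28 | (1R,3E)-1-{(2S,3R)-2-[(1Z)-2-iodoprop-1-en-1-yl]-4-methylidene-5-oxooxolan-3-yl}-3-methyl-6-oxohex-3-en-1-yl (2R,3S)-2,3-dimethyloxirane-2-carboxylate | C=C1C(=O)O[C@H](/C=C(/C)I)[C@H]1[C@H](OC(=O)[C@]2(C)O[C@H]2C)C/C(C)=C/CC=O | intermediate
29 | dichloro[(1Z)-1-{(2S,3R)-3-[(1R,3E)-1-{[(2R,3S)-2,3-dimethyloxiran-2-yl]carbonyloxy}-3-methyl-6-oxohex-3-en-1-yl]-4-methylidene-5-oxooxolan-2-yl}prop-1-en-2-yl]chromium | C=C1C(=O)O[C@H](/C=C(/C)[Cr](Cl)Cl)[C@H]1[C@H](OC(=O)[C@]2(C)O[C@H]2C)C/C(C)=C/CC=O | intermediate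
30 | (1(10)E,4Z)-3-hydroxy-8β-{[(2R,3S)-2,3-dimethyloxiran-2-yl]carbonyloxy}germacra-1(10),4,11(13)-trien-6α,12-olide (6R,7R,8R; both C3 epimers) | C=C1C(=O)O[C@@H]2/C=C(/C)C(O)C/C=C(\C)C[C@@H](OC(=O)[C@]3(C)O[C@H]3C)[C@@H]12 | intermediate
31 | (1(10)E,4Z)-3-oxo-8β-{[(2R,3S)-2,3-dimethyloxiran-2-yl]carbonyloxy}germacra-1(10),4,11(13)-trien-6α,12-olide (6R,7R,8R) | C=C1C(=O)O[C@@H]2/C=C(/C)C(=O)C/C=C(\C)C[C@@H](OC(=O)[C@]3(C)O[C@H]3C)[C@@H]12 | intermediate
32 | (1(10)E,4Z)-3β-hydroxy-8β-{[(2R,3S)-2,3-dimethyloxiran-2-yl]carbonyloxy}germacra-1(10),4,11(13)-trien-6α,12-olide (3S,6R,7R,8R) | C=C1C(=O)O[C@@H]2/C=C(/C)[C@@H](O)C/C=C(\C)C[C@@H](OC(=O)[C@]3(C)O[C@H]3C)[C@@H]12 | intermediate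
33 | (4Z)-1β,10α-epoxy-3β-hydroxy-8β-{[(2R,3S)-2,3-dimethyloxiran-2-yl]carbonyloxy}germacra-4,11(13)-dien-6α,12-olide (1R,3S,6R,7R,8R,10R) | C=C1C(=O)O[C@@H]2/C=C(/C)[C@@H](O)C[C@H]3O[C@]3(C)C[C@@H](OC(=O)[C@]3(C)O[C@H]3C)[C@@H]12 | target

## Step count and risks

Total steps: 22. Longest linear sequence: 16 steps (steps 7–14, then 15–22).

The three steps most likely to fail:

Step 19, the Nozaki–Hiyama–Kishi ring closure. The strained ten-membered ring may not close with the bulky epoxy ester in place, or the chromium reagent may damage that ester. The fallback moves the ring closure ahead of the side-chain installation and sets out from 25. Desilylation of 25 (HF·pyridine, pyridine, THF) gives the seco-diol F1. Selective oxidation of its primary hydroxyl (TEMPO, PhI(OAc)2, CH2Cl2) gives the hydroxy aldehyde F2. The same CrCl2/NiCl2 coupling, now on the less hindered free 8α-alcohol, gives the macrocyclic 3,8-diol F3. MnO2 in CH2Cl2 oxidises only the allylic C3 hydroxyl and gives the 8α-hydroxy enone F4. Mitsunobu esterification of F4 with acid 3 (PPh3, DIAD) inverts C8 and rejoins the route at 31.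

Step 21, the ketoreductase reduction. The enzyme may not accept the macrocyclic enone, or the α-methylene lactone may alkylate and deactivate it. The fallback replaces the biocatalytic reduction by a reagent-controlled chemical one, sets out from 31 and returns at 32. It uses (R)-2-methyl-CBS-oxazaborolidine (20 mol%) with catecholborane in toluene at −78 °C, where the alkenyl side of the ketone acts as the large group and the (3S)-alcohol results; it makes no new compound (F0).

Step 16, the Mitsunobu inversion. The hindered homoallylic C8 alcohol may eliminate instead of undergoing substitution. The fallback inverts C8 by oxidation and reduction, sets out from 25 and returns at 26. Dess–Martin oxidation (NaHCO3, CH2Cl2, 0 °C) gives the C8 ketone F5. Catalyst-controlled reduction with (S)-2-methyl-CBS-oxazaborolidine and catecholborane (toluene, −78 °C) gives the 8β-alcohol F6. Yamaguchi esterification of F6 with acid 3 (2,4,6-trichlorobenzoyl chloride, Et3N, DMAP, toluene) proceeds with retention and gives 26.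

Further compounds

F1 | step 19 | (4R,5S)-4-[(1S,3E)-1,6-dihydroxy-3-methylhex-3-en-1-yl]-5-[(1Z)-2-iodoprop-1-en-1-yl]-3-methylideneoxolan-2-one | C=C1C(=O)O[C@H](/C=C(/C)I)[C@H]1[C@@H](O)C/C(C)=C/CCO
F2 | step 19 | (3E,6S)-6-hydroxy-6-{(2S,3R)-2-[(1Z)-2-iodoprop-1-en-1-yl]-4-methylidene-5-oxooxolan-3-yl}-4-methylhex-3-enal | C=C1C(=O)O[C@H](/C=C(/C)I)[C@H]1[C@@H](O)C/C(C)=C/CC=O
F3 | step 19 | (1(10)E,4Z)-3,8α-dihydroxygermacra-1(10),4,11(13)-trien-6α,12-olide (6R,7R,8S; both C3 epimers) | C=C1C(=O)O[C@@H]2/C=C(/C)C(O)C/C=C(\C)C[C@H](O)[C@@H]12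
F4 | step 19 | (1(10)E,4Z)-8α-hydroxy-3-oxogermacra-1(10),4,11(13)-trien-6α,12-olide (6R,7R,8S) | C=C1C(=O)O[C@@H]2/C=C(/C)C(=O)C/C=C(\C)C[C@H](O)[C@@H]12
F0 | step 21 | none | none
F5 | step 16 | (4S,5S)-4-[(3E)-6-{[tert-butyl(diphenyl)silyl]oxy}-3-methylhex-3-enoyl]-5-[(1Z)-2-iodoprop-1-en-1-yl]-3-methylideneoxolan-2-one | C=C1C(=O)O[C@H](/C=C(/C)I)[C@H]1C(=O)C/C(C)=C/CCO[Si](c1ccccc1)(c1ccccc1)C(C)(C)C
F6 | step 16 | (4R,5S)-4-[(1R,3E)-6-{[tert-butyl(diphenyl)silyl]oxy}-1-hydroxy-3-methylhex-3-en-1-yl]-5-[(1Z)-2-iodoprop-1-en-1-yl]-3-methylideneoxolan-2-one | C=C1C(=O)O[C@H](/C=C(/C)I)[C@H]1[C@H](O)C/C(C)=C/CCO[Si](c1ccccc1)(c1ccccc1)C(C)(C)C
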